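Eremophilane numbering is used (ring A: C1–C5 and C10; ring B: C5–C10). Ring B carries an isopropenyl group on C7 trans to an oxygen on C8, a homoallylic alcohol of the kind a carbonyl-ene reaction produces, so the route disconnects C7–C8 to a C8 aldehyde and a prenyl group on quaternary C5. In a single operation the aluminium-promoted cyclisation forms ring B, fixes both new stereocentres (C7, C8), generates the isopropenyl unit from a prenyl methyl and delivers the C8 alcohol unprotected next to the C9 silyl ether. The precursor is a ring A cyclohexanone bearing cis prenyl (C5) and 2-oxo-1-silyloxyethyl (C10) groups, assembled by Mukaiyama–Michael addition to an enantioenriched 4-prenylcyclohexenone.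

Key step: step 8

Remark 1: in the Why lines the monocyclic intermediates carry the eremophilane locants of the carbons they become; in enone 8 the carbonyl is C2, the alkene carbons are C1 and C10, the quaternary carbon is C5 and the methyl-bearing CH is C4.
Remark 2: the phosphoramidite enantiomer in step 1 is assumed to be the one that delivers the methyl group to give the 3S centre of enolate 3.
Remark 3: the epoxide and carbinol configurations drawn for 6 and 7 are those expected for attack trans to the ring methyl groups; they are destroyed by step 5 and either isomer serves.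
Remark 4: the target has 4S,5R,7R,8R,9S,10S configuration, with a cis ring fusion (C10–H cis to the C5 methyl), cis C4/C5 methyls, equatorial C7 isopropenyl and C8 acetate, and an axial C9 ester.

Step 1
Reactants: 1 2-methylcyclohex-2-en-1-one; 2 prenyl bromide (1-bromo-3-methylbut-2-ene)
Product: 4 (2R,3S)-2,3-dimethyl-2-(3-methylbut-2-en-1-yl)cyclohexan-1-one, via dimethylaluminium enolate 3 (not isolated)
Conditions: AlMe3, Cu(O2CC4H3S) (copper thiophene-2-carboxylate, cat.), BINOL/bis(1-phenylethyl)amine phosphoramidite (cat.), Et2O, -30 °C; then MeLi, THF/DMPU, -30 °C; then 2, -30 °C → rt; 1 M HCl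
Reagents that add atoms: trimethylaluminium, C[Al](C)C
Why: Copper-catalysed asymmetric conjugate addition of AlMe3 to the 2-substituted enone sets the methyl-bearing centre under ligand control, and the regiodefined enolate, made nucleophilic as its lithium aluminate, is C-alkylated by the allylic bromide on the face opposite the adjacent methyl group (axial entry into the half-chair), which fixes the quaternary centre with the two methyl groups cis (tandem conjugate addition–enolate alkylation).

Step 2
Reactants: 4 (2R,3S)-2,3-dimethyl-2-(3-methylbut-2-en-1-yl)cyclohexan-1-one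
Product: 5 (5S,6R)-5,6-dimethyl-6-(3-methylbut-2-en-1-yl)cyclohex-2-en-1-one
Conditions: IBX (2-iodoxybenzoic acid), DMSO/toluene, 70 °C
Reagents that add atoms: none
Why: IBX α,β-dehydrogenation of a ketone can only run toward the CH2 side because the other α-carbon is quaternary, the isolated trisubstituted alkene is not attacked at this temperature, and no stereocentre is touched.

Step 3
Reactants: 5 (5S,6R)-5,6-dimethyl-6-(3-methylbut-2-en-1-yl)cyclohex-2-en-1-one
Product: 6 (1S,3R,4S,6S)-3,4-dimethyl-3-(3-methylbut-2-en-1-yl)-7-oxabicyclo[4.1.0]heptan-2-one (epoxide oxygen trans to both methyl groups)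
Conditions: 30% H2O2, NaOH (cat.), MeOH, 0 °C
Reagents that add atoms: hydrogen peroxide, OO
Why: Weitz–Scheffer nucleophilic epoxidation touches only the electron-poor enone double bond and leaves the prenyl alkene alone, the hydroperoxide adding axially trans to the ring methyl groups; the epoxide configuration is of no consequence because both new centres are lost by step 5.

Step 4
Reactants: 6 (1S,3R,4S,6S)-3,4-dimethyl-3-(3-methylbut-2-en-1-yl)-7-oxabicyclo[4.1.0]heptan-2-one
Product: 7 (1S,4R,5S)-4,5-dimethyl-4-(3-methylbut-2-en-1-yl)cyclohex-2-en-1-ol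
Conditions: N2H4·H2O, AcOH (cat.), MeOH, 0 °C → rt, argon
Reagents that add atoms: none
Why: Wharton transposition, in which the epoxy hydrazone fragments with loss of N2 so that the alkene moves next to the quaternary carbon and the oxygen stays on the former β-carbon; the two ring stereocentres are not involved, and argon prevents diimide formation that could reduce the alkenes.

Step 5
Reactants: 7 (1S,4R,5S)-4,5-dimethyl-4-(3-methylbut-2-en-1-yl)cyclohex-2-en-1-ol
Product: 8 (4R,5S)-4,5-dimethyl-4-(3-methylbut-2-en-1-yl)cyclohex-2-en-1-one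
Conditions: MnO2, CH2Cl2, rt
Reagents that add atoms: none
Why: MnO2 oxidises the allylic alcohol selectively to the transposed enone, erasing the carbinol centre and leaving the prenyl group untouched.

Step 6
Reactants: 9 (tert-butyldimethylsilyloxy)acetaldehyde
Product: 10 (Z)-1,2-bis(tert-butyldimethylsilyloxy)ethene
Conditions: TBSOTf, Et3N, CH2Cl2, 0 °C → rt
Reagents that add atoms: tert-butyldimethylsilyl trifluoromethanesulfonate, CC(C)(C)[Si](C)(C)OS(=O)(=O)C(F)(F)F
Why: Soft enolisation of the α-silyloxy aldehyde with silyl triflate and amine gives the enediol bis-silyl ether, the Z isomer being the favoured geometry for 1,2-dioxygenated alkenes; the product is symmetrical, so its two nucleophilic carbons are equivalent and the next step has no regiochemical issue.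

Step 7
Reactants: 8 (4R,5S)-4,5-dimethyl-4-(3-methylbut-2-en-1-yl)cyclohex-2-en-1-one; 10 (Z)-1,2-bis(tert-butyldimethylsilyloxy)ethene
Product: 12 (2R)-2-(tert-butyldimethylsilyloxy)-2-[(1S,2R,3S)-2,3-dimethyl-2-(3-methylbut-2-en-1-yl)-5-oxocyclohexyl]acetaldehyde, via difluoroboron enolate 11 (not isolated)
Conditions: BF3·OEt2 (1 equiv), CH2Cl2, -78 °C, slow addition of 10; NaHCO3 aq at -78 °C
Reagents that add atoms: none
Why: Mukaiyama–Michael addition in which the BF3-bound enone is attacked at C10 along the axial trajectory anti to the axial C5 methyl and the C4 methyl (chair-like enolate), placing the new chain cis to the prenyl group, while C9 should be set in an open transition state with its hydrogen in the crowded position and its silyloxy group anti to quaternary C5; fluoride passes from boron to silicon, so one equivalent of Lewis acid is used up per addition and the freed aldehyde is not activated toward aldol with excess donor or premature cyclisation, aqueous bicarbonate then hydrolyses boron enolate 11 to the ketone, and any C9 epimer is removed by chromatography.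

Step 8
Reactants: 12 (2R)-2-(tert-butyldimethylsilyloxy)-2-[(1S,2R,3S)-2,3-dimethyl-2-(3-methylbut-2-en-1-yl)-5-oxocyclohexyl]acetaldehyde
Product: 13 (4S,5R,7R,8R,9R,10S)-9-(tert-butyldimethylsilyloxy)-8-hydroxyeremophil-11-en-2-one (cis-decalin; C7 isopropenyl, C8 hydroxyl and C9 silyloxy all equatorial on ring B)
Conditions: Me2AlCl (2.5 equiv), CH2Cl2, -78 → -40 °C; cold 1 M HCl
Reagents that add atoms: none
Why: Me2AlCl binds the aldehyde oxygen of 12, and the prenyl alkene then bonds through its less substituted carbon (C7) to the aldehyde carbon (C8) while a methyl hydrogen passes to oxygen in a concerted six-centre ene process, so the isopropenyl group arises on C7 and the alcohol–aluminium complex loses methane, removing the proton that would otherwise start cationic side reactions. The closest known reaction is the Lewis-acid type 1 intramolecular carbonyl-ene cyclisation of 7-methyloct-6-enals, of which citronellal to isopulegol is the standard case. Ring B (C5–C6–C7–C8–C9–C10) closes as a six-membered chair by C7–C8 bond formation, cis-fused to ring A because the aldehyde-bearing chain on C10 is axial and the prenyl group on C5 equatorial on the same face. C7 and C8 are controlled by that chair, in which the developing isopropenyl group and the aluminium-bound oxygen both sit equatorial and so end up trans. The step needs selection between the two chairs that would give opposite C7/C8 configurations, and the C9 silyloxy group secures it, being equatorial in the chair leading to 13 and 1,3-diaxial to the C5 methyl in the other. It also needs chemoselectivity for the aldehyde over the ring A ketone, which follows from the far greater enophilicity of a Lewis-acid-bound aldehyde at low temperature.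

Step 9
Reactants: 13 (4S,5R,7R,8R,9R,10S)-9-(tert-butyldimethylsilyloxy)-8-hydroxyeremophil-11-en-2-one
Product: 14 (4S,5R,7R,8R,9R,10S)-8-acetoxy-9-(tert-butyldimethylsilyloxy)eremophil-11-en-2-one
Conditions: Ac2O, pyridine, DMAP (cat.), CH2Cl2, rt
Reagents that add atoms: acetic anhydride, CC(=O)OC(C)=O
Why: DMAP-catalysed acetylation of the only free hydroxyl (equatorial, on C8), with no change at any stereocentre.

Step 10
Reactants: 14 (4S,5R,7R,8R,9R,10S)-8-acetoxy-9-(tert-butyldimethylsilyloxy)eremophil-11-en-2-one
Product: 15 (4S,5R,7R,8R,9R,10S)-8-acetoxy-9-(tert-butyldimethylsilyloxy)-2,2-(ethylenedioxy)eremophil-11-ene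
Conditions: TMSOCH2CH2OTMS, TMSOTf (cat.), CH2Cl2, -78 → -20 °C; pyridine
Reagents that add atoms: 1,2-bis(trimethylsilyloxy)ethane, C[Si](C)(C)OCCO[Si](C)(C)C
Why: Silyl-triflate-catalysed acetalisation with the bis-silyl glycol ether converts the unhindered ring A ketone into its dioxolane under non-protic conditions that spare the silyl ether, the acetate and the isopropenyl group, and the irreversible formation of hexamethyldisiloxane drives it despite the axial C–O bond that the ketal places syn to C9.

Step 11
Reactants: 15 (4S,5R,7R,8R,9R,10S)-8-acetoxy-9-(tert-butyldimethylsilyloxy)-2,2-(ethylenedioxy)eremophil-11-ene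
Product: 16 (4S,5R,7R,8R,9R,10S)-8-acetoxy-2,2-(ethylenedioxy)-9-hydroxyeremophil-11-ene (C9 hydroxyl equatorial, trans to the acetate)
Conditions: HF·pyridine, pyridine, THF, 0 °C → rt
Reagents that add atoms: none
Why: Buffered HF-pyridine cleaves the secondary silyl ether through formation of the strong Si–F bond, and the weakly acidic, non-basic medium keeps the neighbouring acetate from migrating and is tolerated by the dioxolane.

Step 12
Reactants: 16 (4S,5R,7R,8R,9R,10S)-8-acetoxy-2,2-(ethylenedioxy)-9-hydroxyeremophil-11-ene
Product: 17 (4S,5R,7R,8R,10S)-8-acetoxy-2,2-(ethylenedioxy)eremophil-11-en-9-one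
Conditions: Dess–Martin periodinane, NaHCO3, CH2Cl2, 0 °C → rt
Reagents that add atoms: none
Why: Dess–Martin oxidation under bicarbonate buffer gives the α-acetoxy ketone without a base able to enolise C8 or C10, and both flanking centres already hold their more stable arrangement (equatorial acetate; cis fusion enforced by the equatorial isopropenyl group), so no epimerisation is expected.

Step 13
Reactants: 17 (4S,5R,7R,8R,10S)-8-acetoxy-2,2-(ethylenedioxy)eremophil-11-en-9-one
Product: 18 (4S,5R,7R,8R,9S,10S)-8-acetoxy-2,2-(ethylenedioxy)-9-hydroxyeremophil-11-ene (C9 hydroxyl axial, cis to the acetate)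
Conditions: LiBH(s-Bu)3, THF, -78 °C; AcOH, -78 °C
Reagents that add atoms: none
Why: Diastereoselective hydride reduction in which the bulky borohydride reaches the C9 carbonyl from the open equatorial side, the axial side lying in the concave face of the cis-decalin under the syn-axial C4–C5 bond, which gives the axial alcohol with the C9 configuration of the target; the acetic acid quench at -78 °C protonates the alkoxide before the cis acetate can migrate.

Step 14
Reactants: 19 3-methylbut-2-enoic acid (senecioic acid), two molecules per molecule of anhydride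
Product: 20 3-methylbut-2-enoic anhydride (senecioic anhydride)
Conditions: 19 (2.0 equiv), DCC (1.0 equiv), CH2Cl2, 0 °C → rt; filtration
Reagents that add atoms: 3-methylbut-2-enoic acid (the second molecule of 19, which supplies the second acyl group), CC(C)=CC(=O)O
Why: Carbodiimide dehydration, in which the O-acylisourea formed from one molecule of the acid is attacked by the carboxyl group of a second molecule, gives the symmetrical anhydride and the insoluble urea that is filtered off, and with no base present the conjugated double bonds stay in place.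

Step 15
Reactants: 18 (4S,5R,7R,8R,9S,10S)-8-acetoxy-2,2-(ethylenedioxy)-9-hydroxyeremophil-11-ene; 20 3-methylbut-2-enoic anhydride
Product: 21 (4S,5R,7R,8R,9S,10S)-8-acetoxy-2,2-(ethylenedioxy)-9-(3-methylbut-2-enoyloxy)eremophil-11-ene
Conditions: Sc(OTf)3 (5 mol%), MeCN, -20 → 0 °C
Reagents that add atoms: none
Why: Sc(OTf)3-catalysed acylation with an anhydride esterifies hindered secondary alcohols under Lewis-acidic rather than basic conditions, so the acetate should not migrate to the cis hydroxyl and the senecioyl group cannot deconjugate through a vinylketene; only the O–H bond reacts, so C9 keeps its configuration.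

Step 16
Reactants: 21 (4S,5R,7R,8R,9S,10S)-8-acetoxy-2,2-(ethylenedioxy)-9-(3-methylbut-2-enoyloxy)eremophil-11-ene
Product: 22 (4S,5R,7R,8R,9S,10S)-8-acetoxy-9-(3-methylbut-2-enoyloxy)eremophil-11-en-2-one (CNP0150397.1)
Conditions: PPTS, acetone/H2O, 40 °C
Reagents that add atoms: water, O
Why: Pyridinium tosylate in wet acetone hydrolyses the dioxolane (helped by relief of the axial C–O/C9 interaction) in a medium too mild to cleave either ester or to move the isopropenyl double bond, and no stereocentre is α to the liberated ketone.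

Compound list
1 | 2-methylcyclohex-2-en-1-one | CC1=CCCCC1=O | starting material
2 | prenyl bromide (1-bromo-3-methylbut-2-ene) | CC(C)=CCBr | starting material
3 | dimethylaluminium (3S)-2,3-dimethylcyclohex-1-en-1-olate | CC1=C(O[Al](C)C)CCC[C@@H]1C | intermediate (not isolated)
4 | (2R,3S)-2,3-dimethyl-2-(3-methylbut-2-en-1-yl)cyclohexan-1-one (methyl groups cis) | CC(C)=CC[C@@]1(C)C(=O)CCC[C@@H]1C | intermediate
5 | (5S,6R)-5,6-dimethyl-6-(3-methylbut-2-en-1-yl)cyclohex-2-en-1-one | CC(C)=CC[C@@]1(C)C(=O)C=CC[C@@H]1C | intermediate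
6 | (1S,3R,4S,6S)-3,4-dimethyl-3-(3-methylbut-2-en-1-yl)-7-oxabicyclo[4.1.0]heptan-2-one (epoxide oxygen trans to the methyl groups) | CC(C)=CC[C@@]1(C)C(=O)[C@H]2O[C@H]2C[C@@H]1C | intermediate
7 | (1S,4R,5S)-4,5-dimethyl-4-(3-methylbut-2-en-1-yl)cyclohex-2-en-1-ol | CC(C)=CC[C@@]1(C)C=C[C@@H](O)C[C@@H]1C | intermediate
8 | (4R,5S)-4,5-dimethyl-4-(3-methylbut-2-en-1-yl)cyclohex-2-en-1-one | CC(C)=CC[C@@]1(C)C=CC(=O)C[C@@H]1C | intermediate
9 | (tert-butyldimethylsilyloxy)acetaldehyde | CC(C)(C)[Si](C)(C)OCC=O | starting material
10 | (Z)-1,2-bis(tert-butyldimethylsilyloxy)ethene | CC(C)(C)[Si](C)(C)O/C=C\O[Si](C)(C)C(C)(C)C | intermediate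
11 | difluoroboron enolate of 12 (O–BF2 on the ring oxygen, C1=C2 double bond) | CC(C)=CC[C@@]1(C)[C@H](C=C(OB(F)F)C[C@@H]1C)[C@@H](O[Si](C)(C)C(C)(C)C)C=O | intermediate (not isolated)
12 | (2R)-2-(tert-butyldimethylsilyloxy)-2-[(1S,2R,3S)-2,3-dimethyl-2-(3-methylbut-2-en-1-yl)-5-oxocyclohexyl]acetaldehyde (side chain cis to prenyl, trans to both methyls) | CC(C)=CC[C@@]1(C)[C@H](CC(=O)C[C@@H]1C)[C@@H](O[Si](C)(C)C(C)(C)C)C=O | intermediate
13 | (4S,5R,7R,8R,9R,10S)-9-(tert-butyldimethylsilyloxy)-8-hydroxyeremophil-11-en-2-one | C=C(C)[C@H]1C[C@@]2(C)[C@H](CC(=O)C[C@@H]2C)[C@@H](O[Si](C)(C)C(C)(C)C)[C@@H]1O | intermediate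
14 | (4S,5R,7R,8R,9R,10S)-8-acetoxy-9-(tert-butyldimethylsilyloxy)eremophil-11-en-2-one | C=C(C)[C@H]1C[C@@]2(C)[C@H](CC(=O)C[C@@H]2C)[C@@H](O[Si](C)(C)C(C)(C)C)[C@@H]1OC(C)=O | intermediate
15 | (4S,5R,7R,8R,9R,10S)-8-acetoxy-9-(tert-butyldimethylsilyloxy)-2,2-(ethylenedioxy)eremophil-11-ene | C=C(C)[C@H]1C[C@@]2(C)[C@H](CC3(OCCO3)C[C@@H]2C)[C@@H](O[Si](C)(C)C(C)(C)C)[C@@H]1OC(C)=O | intermediate
16 | (4S,5R,7R,8R,9R,10S)-8-acetoxy-2,2-(ethylenedioxy)-9-hydroxyeremophil-11-ene (equatorial C9–OH) | C=C(C)[C@H]1C[C@@]2(C)[C@H](CC3(OCCO3)C[C@@H]2C)[C@@H](O)[C@@H]1OC(C)=O | intermediate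
17 | (4S,5R,7R,8R,10S)-8-acetoxy-2,2-(ethylenedioxy)eremophil-11-en-9-one | C=C(C)[C@H]1C[C@@]2(C)[C@H](CC3(OCCO3)C[C@@H]2C)C(=O)[C@@H]1OC(C)=O | intermediate
18 | (4S,5R,7R,8R,9S,10S)-8-acetoxy-2,2-(ethylenedioxy)-9-hydroxyeremophil-11-ene (axial C9–OH) | C=C(C)[C@H]1C[C@@]2(C)[C@H](CC3(OCCO3)C[C@@H]2C)[C@H](O)[C@@H]1OC(C)=O | intermediate
19 | 3-methylbut-2-enoic acid (senecioic acid) | CC(C)=CC(=O)O | starting material
20 | 3-methylbut-2-enoic anhydride | CC(C)=CC(=O)OC(=O)C=C(C)C | intermediate
21 | (4S,5R,7R,8R,9S,10S)-8-acetoxy-2,2-(ethylenedioxy)-9-(3-methylbut-2-enoyloxy)eremophil-11-ene | C=C(C)[C@H]1C[C@@]2(C)[C@H](CC3(OCCO3)C[C@@H]2C)[C@H](OC(=O)C=C(C)C)[C@@H]1OC(C)=O | intermediate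
22 | (4S,5R,7R,8R,9S,10S)-8-acetoxy-9-(3-methylbut-2-enoyloxy)eremophil-11-en-2-one (CNP0150397.1) | C=C(C)[C@H]1C[C@@]2(C)[C@H](CC(=O)C[C@@H]2C)[C@H](OC(=O)C=C(C)C)[C@@H]1OC(C)=O | target

Total step count: 16. Longest linear sequence: 14 steps (steps 1–5, 7–13, 15 and 16); steps 6 and 14 prepare the two side-arm reagents.

Steps most likely to fail

Step 7. The addition may be slow at the β-carbon next to the quaternary centre, the silyloxy-bearing centre C9 may form with poor facial control, and the freed aldehyde may be consumed by aldol chain extension. The fallback sets out from enone 8 and returns to the route at keto aldehyde 12. Commercial methyl (tert-butyldimethylsilyloxy)acetate would be converted with LiN(i-Pr)2 and TMSCl (THF, -78 °C) into the far more nucleophilic ketene silyl acetal (Z)-1-methoxy-1-(trimethylsilyloxy)-2-(tert-butyldimethylsilyloxy)ethene F1. Its Mukaiyama–Michael addition to 8 (TiCl4, CH2Cl2, -78 °C) should give methyl (2R)-2-(tert-butyldimethylsilyloxy)-2-[(1S,2R,3S)-2,3-dimethyl-2-(3-methylbut-2-en-1-yl)-5-oxocyclohexyl]acetate F2, an ester that can neither oligomerise by aldol addition nor cyclise early and whose C9 epimers can be separated at this stage. Excess i-Bu2AlH (CH2Cl2, -78 → 0 °C) would reduce ketone and ester to (2R)-2-(tert-butyldimethylsilyloxy)-2-[(1S,2R,3S)-5-hydroxy-2,3-dimethyl-2-(3-methylbut-2-en-1-yl)cyclohexyl]ethan-1-ol F3 (ring carbinol as either epimer), and buffered Dess–Martin oxidation of both hydroxyls leads back to 12.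

Step 8. The two chair transition states, or the equatorial and axial placements of the bound carbonyl oxygen, may be poorly discriminated, and Lewis-acid-induced cationic pathways may compete with the concerted ene process. The fallback sets out from 12 and returns at 13, replacing the ene reaction by an intramolecular allylmetal addition. Catalytic SeO2 with t-BuOOH (CH2Cl2, rt) would oxidise the E methyl of the prenyl group to give (2R)-2-(tert-butyldimethylsilyloxy)-2-[(1S,2R,3S)-2-[(2E)-4-hydroxy-3-methylbut-2-en-1-yl]-2,3-dimethyl-5-oxocyclohexyl]acetaldehyde F4. Appel bromination (CBr4, PPh3, CH2Cl2, 0 °C) gives (2R)-2-(tert-butyldimethylsilyloxy)-2-[(1S,2R,3S)-2-[(2E)-4-bromo-3-methylbut-2-en-1-yl]-2,3-dimethyl-5-oxocyclohexyl]acetaldehyde F5. CrCl2 (THF, rt; Nozaki–Hiyama-type allylation) then forms an allylchromium species that adds through its γ-carbon (C7) to the aldehyde only, in a closed chair that again places the new isopropenyl and hydroxyl groups trans, to give 13 under neutral conditions.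

Step 13. The acetyl group may migrate to, or be lost at, the newly formed cis alkoxide, giving mixtures of regioisomeric monoacetates. The fallback sets out from ketone 17 and returns at 18, accepting loss of the acetate instead of fighting it. LiAlH4 (THF, -78 → 0 °C) would reduce the ketone from the same open equatorial side and cleave the acetate, giving (4S,5R,7R,8R,9S,10S)-2,2-(ethylenedioxy)eremophil-11-ene-8,9-diol F6 (C8 hydroxyl equatorial, C9 hydroxyl axial). Formation of the dibutylstannylene acetal (Bu2SnO, toluene, reflux) and treatment with AcCl (0 °C) acetylates the equatorial C8 oxygen of such an axial–equatorial cis-diol selectively and leads to 18. Any acetate mixture from the main step can be funnelled into F6 by K2CO3 in MeOH.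

Further compounds
F1 | step 7 | (Z)-1-methoxy-1-(trimethylsilyloxy)-2-(tert-butyldimethylsilyloxy)ethene | C[Si](C)(C)O/C(OC)=C\O[Si](C)(C)C(C)(C)C
F2 | step 7 | methyl (2R)-2-(tert-butyldimethylsilyloxy)-2-[(1S,2R,3S)-2,3-dimethyl-2-(3-methylbut-2-en-1-yl)-5-oxocyclohexyl]acetate | CC(C)=CC[C@@]1(C)[C@H](CC(=O)C[C@@H]1C)[C@@H](O[Si](C)(C)C(C)(C)C)C(=O)OC
F3 | step 7 | (2R)-2-(tert-butyldimethylsilyloxy)-2-[(1S,2R,3S)-5-hydroxy-2,3-dimethyl-2-(3-methylbut-2-en-1-yl)cyclohexyl]ethan-1-ol (ring carbinol either epimer) | CC(C)=CC[C@@]1(C)[C@H](CC(O)C[C@@H]1C)[C@@H](O[Si](C)(C)C(C)(C)C)CO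
F4 | step 8 | (2R)-2-(tert-butyldimethylsilyloxy)-2-[(1S,2R,3S)-2-[(2E)-4-hydroxy-3-methylbut-2-en-1-yl]-2,3-dimethyl-5-oxocyclohexyl]acetaldehyde | OC/C(C)=C/C[C@@]1(C)[C@H](CC(=O)C[C@@H]1C)[C@@H](O[Si](C)(C)C(C)(C)C)C=O
F5 | step 8 | (2R)-2-(tert-butyldimethylsilyloxy)-2-[(1S,2R,3S)-2-[(2E)-4-bromo-3-methylbut-2-en-1-yl]-2,3-dimethyl-5-oxocyclohexyl]acetaldehyde | BrC/C(C)=C/C[C@@]1(C)[C@H](CC(=O)C[C@@H]1C)[C@@H](O[Si](C)(C)C(C)(C)C)C=O
F6 | step 13 | (4S,5R,7R,8R,9S,10S)-2,2-(ethylenedioxy)eremophil-11-ene-8,9-diol | C=C(C)[C@H]1C[C@@]2(C)[C@H](CC3(OCCO3)C[C@@H]2C)[C@H](O)[C@@H]1O
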